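The readings were generated by integration on assumed constants.

Follow the leftover: let a be the fraction of the charged first end groups still unreacted in the flask.

| flask | first end groups | second end groups | remark | time |
|---|---|---|---|---|
| red | 2.2 M | 1 equiv (fed, over 20 h) | run made earlier |  |
| flask | 1.6 M | 1.00 equiv (fed, over 20 h) |  | 10 d |

red run (percent of the first end groups charged)

| time / d | links / % | first end groups / % |
|---|---|---|
| 1.25 | 62.2 | 37.8 |
| 2.50 | 81.0 | 19.7 |
| 4.00 | 88.3 | 12.2 |
| 5.00 | 89.9 | 8.5 |
| 6.00 | 91.6 | 9.1 |
| 8.00 | 93.6 | 6.0 |

(standard deviation of a reading: 0.5 percentage points)

- each molecule carries two end groups: a chain counts once for every two ends that are left, dead ends included; the units are half of the end groups of the two monomers charged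
- the numbers in the tables scatter with a standard deviation of 0.5 percentage points
- steps that have been proposed: first end groups + second end groups -> links + released group; links -> over-reaction product
- a link that another step uses up counts as cut, two dead ends; so do two ends of one kind that react with each other

1. whether the average number of monomer units in a chain (unreacted monomers counted as chains of one) reaches 7.0 by 10 d (yes / no)
2. average number of monomer units in a chain (unreacted monomers counted as chains of one) at 10 d

A chain counts for two ends left and a unit for two ends charged, so with equal charges the average length is the reciprocal of a plus the fraction of links cut (the Carothers relation). Write the balance of first end groups, with b the free second end groups as a fraction of the same charge: a falls at k times the starting concentration times a times b. Once the feed is over, b equals a at 1.00 equiv, so the reciprocal of a climbs in a straight line.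

In the red run that reciprocal goes from 5.08 at 2.50 d to 16.7 at 8.00 d, so k reads 0.958 M⁻¹ d⁻¹. At 1.6 M the flask's clock is 1.53 d⁻¹, the daily rise of the reciprocal of a.

Now run the flask slowly. At first second end groups are still arriving, over a feed of 20 h that is short against 10 d. My reckoning therefore counts it as a delay of half its length, which puts the reciprocal at 1.64 when the feed ends. In the middle the clock carries it past 7.0 at 4.34 d. At the end it stands at 15.7, and the momentary rate there corresponds to a half-life of first end groups of the logarithm of two times that figure over the clock, 7.09 d. Cuts add directly to a, yet the red run's last links and first end groups sum to 99.6%, with a scatter of 0.5 percentage points per reading.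

The forecast, reading “clean second-order behaviour with balanced ends”, says yes and 15; my reciprocal is a little higher, before any cutting.

    first end groups + second end groups → links + released group (k = 6.60 × 10⁻⁴ M⁻¹ min⁻¹)
    links → over-reaction product (k = 4.50 × 10⁻⁷ min⁻¹)

The flask answers yes, with an average length of 14.4 at 10 d, and it passes 7.0 at 4.46 d. At 10 d the reciprocal of a stands at 15.5, while the over-reaction product is 0.503%, and the half-life of links by that step alone, 1100 d, is far longer than 10 d. Put the clock to the simulated a of 6.45%: the logarithm of two over their product gives 7.02 d for the half-life of first end groups at that time, and the flask's value is 7.1 d.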